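**Plan**
- Retrosynthesis: cut the C11=C12 alkene (Wittig), trace the oxygens at C6, C7 and C8 back to a single C7 ketone, then open ring B at C9–C10 and C5=C6.
- Ring A is bought complete as 2,2,6-trimethylcyclohexanone: its quaternary carbon is C4 with the gem-dimethyl group, its carbonyl carbon is C5 and its only enolisable carbon is the methyl-bearing C10. This is what allows a regiochemically unambiguous, stereoconvergent annulation.
- Forward: the (S)-1-phenylethylamine imine of this ketone is annulated with ethyl (E)-3-methyl-4-oxopent-2-enoate, closing ring B as the Δ5-7-one with C11 as a 9β-ester. The ester is then reduced and masked; 8α-OH, 5α-H and 6α-OH are installed around the C7 ketone; acetylation, C7 reduction, C11 oxidation and olefination finish the chain.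
- Stereochemistry: C10 from the chiral amine (both ketone enantiomers converge); C9 from the compact aza-ene transition state; C8, C5 and C6 from reagent approach to the α face, opposite the axial methyls; C7 from axial hydride delivery; the E alkene from the stabilised ylide.

Key step: step 3

Remark: labdane numbering is used throughout (ring A = C1–C5 and C10, ring B = C5–C10, C11 on C9; α is the face opposite the C10 methyl; TBS = tert-butyldimethylsilyl), and the (S)-amine is assumed to induce in the same sense as it does with imines of 2-methylcyclohexanone.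

**Route**

Step 1
Reactants: 1 2,2,6-trimethylcyclohexanone (racemic); 2 (S)-1-phenylethylamine
Product: 3 (S)-1-phenyl-N-(2,2,6-trimethylcyclohexylidene)ethanamine (both C6 epimers)
Conditions: TiCl4 (0.6 equiv), Et3N (3 equiv), toluene, 0 °C to 110 °C
Reagents that add atoms: none
Why: TiCl4-mediated ketone–amine condensation, in which titanium is both Lewis acid and irreversible water scavenger, should force even this doubly α-branched ketone to the ketimine; the ketone stereocentre does not matter because it is erased in step 3.

Step 2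
Reactants: 4 butane-2,3-dione; 5 ethyl (triphenylphosphoranylidene)acetate
Product: 6 ethyl (E)-3-methyl-4-oxopent-2-enoate
Conditions: excess 4, CH2Cl2, 20 °C
Reagents that add atoms: none
Why: Wittig mono-olefination of the symmetrical 1,2-diketone with a stabilised ylide should stop after one carbonyl (the remaining one becomes a deactivated enone carbonyl) and give the E isomer with the ester trans to acetyl.

Step 3
Reactants: 3 (S)-1-phenyl-N-(2,2,6-trimethylcyclohexylidene)ethanamine; 6 ethyl (E)-3-methyl-4-oxopent-2-enoate
Product: 10 ethyl 4,4,8α,10β-tetramethyl-7-oxo-Δ5-octalin-9β-carboxylate, via secondary enamine 7 (not isolated), via Michael adduct imine 8 (not isolated), via diketo ester 9 (not isolated)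
Conditions: 6 (1.3 equiv), THF (2 M), 60 °C; then 10% aq AcOH/THF, 40 °C; then crude 9, TsOH·H2O (0.3 equiv), toluene, 110 °C, azeotropic removal of water
Reagents that add atoms: none
Why: Imine 3 can tautomerise only toward C10, so both enantiomers of 1 converge on enamine 7, whose C10 adds to C9 of 6 (β to the ketone) in a chair-like aza-ene transition state with N–H transfer to C8; hydrolysis of adduct 8 and acid-catalysed aldol condensation of the C6 enol onto the C5 carbonyl then give 10. The closest known reaction type is the Michael addition of 1-phenylethylamine ketimines of 2-alkylcyclohexanones to electrophilic alkenes followed by Robinson-type aldol condensation. Ring B closes in the 6-(enolendo)-exo-trig aldol mode, the only cyclisation open to 9 because the C5 ketone has no α-hydrogen and attack from C8 would form a four-membered ring. C10 is controlled by the (S)-1-phenylethyl group, whose C–H eclipses the enamine plane on the C4 side so that the acceptor enters anti to phenyl, the face that makes the C10 methyl β; C9 is controlled by the compact orientation of the E-acceptor (acetyl over nitrogen, ester outward), which gives the 9β-ester; C8 is set by suprafacial hydrogen delivery and in any case equilibrates through the C7 enol to the equatorial 8α-methyl. The step needs attack β to the ketone and not β to the ester, secured by the stronger activation by the ketone, and it needs C9 to stay untouched during ring closure, secured by using acid instead of alkoxide (no ester enolisation, no retro-Michael loss of the ketone enolate). Because nitrogen is pressed against the C4 methyls the addition is expected to be slow, hence the concentrated solution, the doubly activated acceptor and prolonged warming.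

Step 4
Reactants: 10 ethyl 4,4,8α,10β-tetramethyl-7-oxo-Δ5-octalin-9β-carboxylate
Product: 11 9β-(hydroxymethyl)-4,4,8α,10β-tetramethyl-Δ5-octalin-7-ol (both C7 epimers)
Conditions: i-Bu2AlH (4.5 equiv), CH2Cl2, −78 °C to 0 °C
Reagents that add atoms: none
Why: Aluminium hydride reduction (ester to primary alcohol, enone by clean 1,2-addition) should remove the epimerisable ester next to C9 directly after the key step; the C7 carbinol configuration is irrelevant because step 5 re-oxidises it.

Step 5
Reactants: 11 9β-(hydroxymethyl)-4,4,8α,10β-tetramethyl-Δ5-octalin-7-ol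
Product: 12 9β-(hydroxymethyl)-4,4,8α,10β-tetramethyl-Δ5-octalin-7-one
Conditions: MnO2 (excess), CH2Cl2, 20 °C
Reagents that add atoms: none
Why: Allylic oxidation with MnO2 should return the C7 carbinol to the enone while leaving the saturated primary alcohol untouched.

Step 6
Reactants: 12 9β-(hydroxymethyl)-4,4,8α,10β-tetramethyl-Δ5-octalin-7-one
Product: 13 9β-[(tert-butyldimethylsilyloxy)methyl]-4,4,8α,10β-tetramethyl-Δ5-octalin-7-one
Conditions: TBSCl, imidazole, DMF, 20 °C
Reagents that add atoms: tert-butyldimethylsilyl chloride, CC(C)(C)[Si](C)(C)Cl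
Why: Silyl ether formation on the only hydroxyl group should mask C11–OH through the enolate, hydrogenation and hydride steps that follow.

Step 7
Reactants: 13 9β-[(tert-butyldimethylsilyloxy)methyl]-4,4,8α,10β-tetramethyl-Δ5-octalin-7-one
Product: 15 9β-[(tert-butyldimethylsilyloxy)methyl]-8α-hydroxy-4,4,8β,10β-tetramethyl-Δ5-octalin-7-one, via potassium dienolate 14 (not isolated)
Conditions: KN(SiMe3)2 (1.1 equiv), THF, −78 °C; then 2-(phenylsulfonyl)-3-phenyloxaziridine, −78 °C; AcOH quench
Reagents that add atoms: 2-(phenylsulfonyl)-3-phenyloxaziridine, O=S(=O)(c1ccccc1)N1OC1c1ccccc1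
Why: Enolate hydroxylation with an N-sulfonyloxaziridine should be regiospecific because C8–H is the only enolisable hydrogen of the enone (C6 is vinylic, C4 and C10 are quaternary), and the oxidant should reach C8 of the cross-conjugated dienolate from the α face, anti to the 9β-CH2OTBS group and to the axial C10 methyl, giving 8α-OH with 8β-methyl.

Step 8
Reactants: 15 9β-[(tert-butyldimethylsilyloxy)methyl]-8α-hydroxy-4,4,8β,10β-tetramethyl-Δ5-octalin-7-one
Product: 16 9β-[(tert-butyldimethylsilyloxy)methyl]-8α-hydroxy-4,4,8β,10β-tetramethyl-trans-decalin-7-one (5α-H)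
Conditions: H2 (4 bar), Pd/C, EtOAc, 20 °C
Reagents that add atoms: none
Why: Heterogeneous catalytic hydrogenation should deliver hydrogen to C5=C6 from the α face, because the β face carries the axial methyls on C4, C8 and C10, which sets the trans ring fusion.

Step 9
Reactants: 16 9β-[(tert-butyldimethylsilyloxy)methyl]-8α-hydroxy-4,4,8β,10β-tetramethyl-trans-decalin-7-one
Product: 18 9β-[(tert-butyldimethylsilyloxy)methyl]-6α,8α-dihydroxy-4,4,8β,10β-tetramethyl-trans-decalin-7-one, via dipotassium enolate alkoxide 17 (not isolated)
Conditions: KN(SiMe3)2 (2.3 equiv), THF, −78 °C; then 2-(phenylsulfonyl)-3-phenyloxaziridine, −78 °C; AcOH quench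
Reagents that add atoms: 2-(phenylsulfonyl)-3-phenyloxaziridine, O=S(=O)(c1ccccc1)N1OC1c1ccccc1
Why: A second enolate hydroxylation with the N-sulfonyloxaziridine should be regiospecific because, with C8 quaternary, the ketone can enolise only toward C6, and the β face of C6 is flanked by three syn-axial methyls, so oxygen should enter from the α face to give the equatorial 6α-alcohol.

Step 10
Reactants: 18 9β-[(tert-butyldimethylsilyloxy)methyl]-6α,8α-dihydroxy-4,4,8β,10β-tetramethyl-trans-decalin-7-one
Product: 19 6α-acetoxy-9β-[(tert-butyldimethylsilyloxy)methyl]-8α-hydroxy-4,4,8β,10β-tetramethyl-trans-decalin-7-one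
Conditions: Ac2O (1.5 equiv), DMAP (cat.), pyridine, CH2Cl2, 0 °C to 20 °C
Reagents that add atoms: acetic anhydride, CC(=O)OC(C)=O
Why: DMAP-catalysed acylation should esterify the secondary 6α-hydroxyl while the tertiary, doubly flanked 8α-hydroxyl stays free; doing this while C7 is still a ketone is what distinguishes O6 from O7.

Step 11
Reactants: 19 6α-acetoxy-9β-[(tert-butyldimethylsilyloxy)methyl]-8α-hydroxy-4,4,8β,10β-tetramethyl-trans-decalin-7-one
Product: 20 6α-acetoxy-9β-[(tert-butyldimethylsilyloxy)methyl]-4,4,8β,10β-tetramethyl-trans-decalin-7β,8α-diol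
Conditions: NaBH4, CeCl3·7H2O, MeOH/THF, −78 °C to −40 °C; AcOH quench
Reagents that add atoms: none
Why: Luche-type borohydride reduction should add hydride to C7 along the axial trajectory from the α face, where only the axial hydrogens on C5 and C9 are met while the β face is blocked by the axial 8β-methyl, giving the equatorial 7β-alcohol; the cold, weakly acidic cerium medium should suppress acetyl migration.

Step 12
Reactants: 20 6α-acetoxy-9β-[(tert-butyldimethylsilyloxy)methyl]-4,4,8β,10β-tetramethyl-trans-decalin-7β,8α-diol
Product: 21 6α-acetoxy-9β-(hydroxymethyl)-4,4,8β,10β-tetramethyl-trans-decalin-7β,8α-diol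
Conditions: HF·pyridine, THF/pyridine, 0 °C
Reagents that add atoms: none
Why: Fluoride-mediated desilylation in a buffered acidic medium should free the primary alcohol without cleaving the acetate or promoting base-catalysed O6-to-O7 acyl transfer.

Step 13
Reactants: 21 6α-acetoxy-9β-(hydroxymethyl)-4,4,8β,10β-tetramethyl-trans-decalin-7β,8α-diol
Product: 22 6α-acetoxy-7β,8α-dihydroxy-4,4,8β,10β-tetramethyl-trans-decalin-9β-carbaldehyde
Conditions: TEMPO (cat.), PhI(OAc)2, CH2Cl2, 20 °C
Reagents that add atoms: none
Why: Oxoammonium-mediated (TEMPO) oxidation is selective for primary over secondary alcohols, so C11 should go to the aldehyde while the hindered 7β-hydroxyl, the tertiary 8α-hydroxyl and the acetate remain.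

Step 14
Reactants: 22 6α-acetoxy-7β,8α-dihydroxy-4,4,8β,10β-tetramethyl-trans-decalin-9β-carbaldehyde; 23 1-(triphenylphosphoranylidene)propan-2-one
Product: 24 (11E)-6α-acetoxy-7β,8α-dihydroxy-14,15-dinorlabd-11-en-13-one (5S,6R,7S,8S,9R,10S)
Conditions: 23 (3 equiv), toluene, 90 °C
Reagents that add atoms: none
Why: Wittig olefination with the stabilised acetonylidene ylide is E-selective and neutral, so the β-hydroxy aldehyde should be extended to the enone without retro-aldol cleavage, acetyl migration or epimerisation at C9.

**Compound list**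

1 | 2,2,6-trimethylcyclohexanone (racemic) | CC1CCCC(C)(C)C1=O | starting material
2 | (S)-1-phenylethylamine | C[C@H](N)c1ccccc1 | starting material
3 | (S)-1-phenyl-N-(2,2,6-trimethylcyclohexylidene)ethanamine (both C6 epimers) | CC1CCCC(C)(C)C1=N[C@@H](C)c1ccccc1 | intermediate
4 | butane-2,3-dione | CC(=O)C(C)=O | starting material
5 | ethyl (triphenylphosphoranylidene)acetate | CCOC(=O)C=P(c1ccccc1)(c1ccccc1)c1ccccc1 | starting material
6 | ethyl (E)-3-methyl-4-oxopent-2-enoate | CCOC(=O)/C=C(\C)C(C)=O | intermediate
7 | secondary enamine, (S)-N-(1-phenylethyl)-2,6,6-trimethylcyclohex-1-en-1-amine | CC1=C(N[C@@H](C)c2ccccc2)C(C)(C)CCC1 | intermediate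
8 | Michael adduct imine, ethyl (2S,3S)-3-methyl-4-oxo-2-[(1R)-1,3,3-trimethyl-2-{[(S)-1-phenylethyl]imino}cyclohexyl]pentanoate | CCOC(=O)[C@@H]([C@H](C)C(C)=O)[C@@]1(C)CCCC(C)(C)C1=N[C@@H](C)c1ccccc1 | intermediate
9 | diketo ester, ethyl (2S,3S)-3-methyl-4-oxo-2-[(1R)-1,3,3-trimethyl-2-oxocyclohexyl]pentanoate | CCOC(=O)[C@@H]([C@H](C)C(C)=O)[C@@]1(C)CCCC(C)(C)C1=O | intermediate
10 | ethyl 4,4,8α,10β-tetramethyl-7-oxo-Δ5-octalin-9β-carboxylate (8β-H, 9α-H) | CCOC(=O)[C@H]1[C@H](C)C(=O)C=C2C(C)(C)CCC[C@@]21C | intermediate
11 | 9β-(hydroxymethyl)-4,4,8α,10β-tetramethyl-Δ5-octalin-7-ol (both C7 epimers) | OC[C@H]1[C@H](C)C(O)C=C2C(C)(C)CCC[C@@]21C | intermediate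
12 | 9β-(hydroxymethyl)-4,4,8α,10β-tetramethyl-Δ5-octalin-7-one | OC[C@H]1[C@H](C)C(=O)C=C2C(C)(C)CCC[C@@]21C | intermediate
13 | 9β-[(tert-butyldimethylsilyloxy)methyl]-4,4,8α,10β-tetramethyl-Δ5-octalin-7-one | CC(C)(C)[Si](C)(C)OC[C@H]1[C@H](C)C(=O)C=C2C(C)(C)CCC[C@@]21C | intermediate
14 | potassium dienolate of 13 (C5=C6 and C7=C8, oxygen on C7) | CC(C)(C)[Si](C)(C)OC[C@H]1C(C)=C([O-])C=C2C(C)(C)CCC[C@@]21C.[K+] | intermediate
15 | 9β-[(tert-butyldimethylsilyloxy)methyl]-8α-hydroxy-4,4,8β,10β-tetramethyl-Δ5-octalin-7-one | CC(C)(C)[Si](C)(C)OC[C@H]1[C@](C)(O)C(=O)C=C2C(C)(C)CCC[C@@]21C | intermediate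
16 | 9β-[(tert-butyldimethylsilyloxy)methyl]-8α-hydroxy-4,4,8β,10β-tetramethyl-trans-decalin-7-one (5α-H) | CC(C)(C)[Si](C)(C)OC[C@H]1[C@](C)(O)C(=O)C[C@H]2C(C)(C)CCC[C@@]21C | intermediate
17 | dipotassium salt of 16 (C8 alkoxide, C6=C7 enolate) | CC(C)(C)[Si](C)(C)OC[C@H]1[C@](C)([O-])C([O-])=C[C@H]2C(C)(C)CCC[C@@]21C.[K+].[K+] | intermediate
18 | 9β-[(tert-butyldimethylsilyloxy)methyl]-6α,8α-dihydroxy-4,4,8β,10β-tetramethyl-trans-decalin-7-one | CC(C)(C)[Si](C)(C)OC[C@H]1[C@](C)(O)C(=O)[C@H](O)[C@H]2C(C)(C)CCC[C@@]21C | intermediate
19 | 6α-acetoxy-9β-[(tert-butyldimethylsilyloxy)methyl]-8α-hydroxy-4,4,8β,10β-tetramethyl-trans-decalin-7-one | CC(C)(C)[Si](C)(C)OC[C@H]1[C@](C)(O)C(=O)[C@H](OC(C)=O)[C@H]2C(C)(C)CCC[C@@]21C | intermediate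
20 | 6α-acetoxy-9β-[(tert-butyldimethylsilyloxy)methyl]-4,4,8β,10β-tetramethyl-trans-decalin-7β,8α-diol | CC(C)(C)[Si](C)(C)OC[C@H]1[C@](C)(O)[C@@H](O)[C@H](OC(C)=O)[C@H]2C(C)(C)CCC[C@@]21C | intermediate
21 | 6α-acetoxy-9β-(hydroxymethyl)-4,4,8β,10β-tetramethyl-trans-decalin-7β,8α-diol | OC[C@H]1[C@](C)(O)[C@@H](O)[C@H](OC(C)=O)[C@H]2C(C)(C)CCC[C@@]21C | intermediate
22 | 6α-acetoxy-7β,8α-dihydroxy-4,4,8β,10β-tetramethyl-trans-decalin-9β-carbaldehyde | O=C[C@H]1[C@](C)(O)[C@@H](O)[C@H](OC(C)=O)[C@H]2C(C)(C)CCC[C@@]21C | intermediate
23 | 1-(triphenylphosphoranylidene)propan-2-one | CC(=O)C=P(c1ccccc1)(c1ccccc1)c1ccccc1 | starting material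
24 | (11E)-6α-acetoxy-7β,8α-dihydroxy-14,15-dinorlabd-11-en-13-one (CNP0136046.1) | CC(=O)/C=C/[C@H]1[C@](C)(O)[C@@H](O)[C@H](OC(C)=O)[C@H]2C(C)(C)CCC[C@@]21C | target

**Step count and risks**

Total step count: 14. Longest linear sequence: 13 steps (steps 1 and 3 to 14, from ketone 1); step 2 is a one-step side branch.

Steps most likely to fail:

Step 3. The aza-ene addition may be too slow: in enamine 7 the N-substituent is pressed against the C4 methyls, which lowers the concentration and nucleophilicity of the reactive tautomer, and acceptor 6 is substituted at both alkene carbons, so acceptor oligomerisation may outrun C–C bond formation. The aldol onto a carbonyl between two quaternary carbons may also stall at 9; this fallback does not address that. The fallback removes the α-methyl from the acceptor and adds it afterwards. It sets out from imine 3, which is combined under the conditions of step 3 with commercial ethyl (E)-4-oxopent-2-enoate F1, a 1,2-disubstituted and much less hindered ene-keto ester that should react through the same compact transition state. Hydrolysis and acid-catalysed condensation should lead through the adduct imine F2 and the diketo ester F3 to the 8-unsubstituted enone ester F4. Deprotonation with LiN(iPr)2 (1.05 equiv, THF, −78 °C) should give the cross-conjugated lithium dienolate F5 at C8, the ketone α′-position, and MeI should alkylate it anti to the 9β-ester. This returns to the route at compound 10; any 8-epimer is harmless because C8 becomes trigonal again in step 7.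

Step 1. The condensation may stop short because ketone and amine are both α-branched, and forcing conditions may erode the amine or cause aldol self-condensation. The fallback replaces carbonyl condensation by C–N cross-coupling and sets out from ketone 1. Its only enolate (LiN(iPr)2, THF, −78 °C) is trapped with PhNTf2 to give 2,6,6-trimethylcyclohex-1-en-1-yl trifluoromethanesulfonate F6. Palladium-catalysed amination of this alkenyl triflate with amine 2 (Pd2(dba)3, BINAP, Cs2CO3, toluene, 100 °C) should give enamine 7, which equilibrates with imine 3, where the route is rejoined. This path has the advantage of producing the reactive tautomer directly.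

Step 14. The stabilised ylide may add too slowly to an aldehyde flanked by a quaternary carbon on each side, giving retro-aldol cleavage of the β-hydroxy aldehyde, epimerisation at C9 or acetyl migration time to compete. The fallback builds the enone in two stages with a small, reactive nucleophile and sets out from aldehyde 22. Addition of the organocerium reagent from prop-1-ynylmagnesium bromide and CeCl3 (excess, THF, −78 °C; aldehyde-selective in the presence of the acetate) should give the propargylic alcohol F7 as a mixture of C11 epimers. A gold-catalysed Meyer–Schuster rearrangement (Ph3PAuNTf2 cat., MeOH, toluene, 50 °C) should then shift the hydroxyl group and deliver the E-enone directly, returning to the route at the target 24.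

Further compounds
F1 | step 3 | ethyl (E)-4-oxopent-2-enoate | CCOC(=O)/C=C/C(C)=O
F2 | step 3 | adduct imine, ethyl 4-oxo-2-[1,3,3-trimethyl-2-{[(S)-1-phenylethyl]imino}cyclohexyl]pentanoate (C9 and C10 as in 8) | CCOC(=O)[C@@H](CC(C)=O)[C@@]1(C)CCCC(C)(C)C1=N[C@@H](C)c1ccccc1
F3 | step 3 | diketo ester, ethyl 4-oxo-2-(1,3,3-trimethyl-2-oxocyclohexyl)pentanoate (C9 and C10 as in 9) | CCOC(=O)[C@@H](CC(C)=O)[C@@]1(C)CCCC(C)(C)C1=O
F4 | step 3 | ethyl 4,4,10β-trimethyl-7-oxo-Δ5-octalin-9β-carboxylate | CCOC(=O)[C@H]1CC(=O)C=C2C(C)(C)CCC[C@@]21C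
F5 | step 3 | lithium dienolate of F4 (C5=C6 and C7=C8, oxygen on C7) | CCOC(=O)[C@H]1C=C([O-])C=C2C(C)(C)CCC[C@@]21C.[Li+]
F6 | step 1 | 2,6,6-trimethylcyclohex-1-en-1-yl trifluoromethanesulfonate | CC1=C(OS(=O)(=O)C(F)(F)F)C(C)(C)CCC1
F7 | step 14 | propargylic alcohol, 6α-acetoxy-9β-(1-hydroxybut-2-yn-1-yl)-4,4,8β,10β-tetramethyl-trans-decalin-7β,8α-diol (C11 epimers) | CC#CC(O)[C@H]1[C@](C)(O)[C@@H](O)[C@H](OC(C)=O)[C@H]2C(C)(C)CCC[C@@]21C
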